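**Retrosynthetic overview**

1. Numbering (daucane): ring A = C1 (quaternary, CH3), C2, C3, C4 (C(OH)iPr), C5 (ring-fusion CH); ring B = C1, C5, C6 (ester carbinol), C7 (CH2), C8 (C–CH3), C9 (=CH), C10 (C=O).
2. Endgame: aryl acetate cleavage ⇐ C8=C9 by dehydrogenation of the C10 ketone ⇐ C6 ester ⇐ C4–OH-directed reduction of a C6 ketone ⇐ base equilibration of a saturated 6,10-dione to the trans ring fusion.
3. Ring B ⇐ ring A by a formal (4+3) annulation that makes C7–C8 and C10–C1 in one operation: rhodium-carbenoid cyclopropanation of a vinyl group, then divinylcyclopropane (Cope) rearrangement.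
4. Enabling feature: C8=C9 lies 1,4 to the C5–C6 bond, so ring B is a latent cyclohepta-1,4-diene; its four carbons C7–C6–C5–C1 are a 2-methyl-1-vinylcyclopentene (ring A alkene C1=C5 plus vinyl C6=C7) and its three carbons C8–C9–C10 are a vinylcarbene.
5. Ring A (C1 methyl, C4 stereocentre) ⇐ (S)-terpinen-4-ol by ozonolysis/aldol ring contraction; order of ring formation: A, then B.

Key step: step 7

Remark (assumption): β is the face of the C1 methyl. The sense of induction of Rh2(S-DOSP)4 is assigned by analogy with its cyclopropanation of monosubstituted alkenes. (S)-Terpinen-4-ol is taken in enantiopure grade. The C5/C6 configurations drawn for 14–20 (expected β-face hydroboration) and the C8 epimer mixture in 19–25 are not carried into the target.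

**Route**

Step 1
Reactants: 1 (S)-terpinen-4-ol
Product: 2 triethylsilyl ether of 1
Conditions: TESOTf, 2,6-lutidine, CH2Cl2, −78 to 0 °C
Reagents that add atoms: triethylsilyl trifluoromethanesulfonate, CC[Si](CC)(CC)OS(=O)(=O)C(F)(F)F
Why: Silyl triflate/2,6-lutidine silylation is the standard protection of a hindered tertiary alcohol, which must be masked against β-elimination and retro-aldol in steps 2–3 and against O–H insertion in step 7.

Step 2
Reactants: 2 triethylsilyl ether of 1
Product: 4 (3S)-6-oxo-3-isopropyl-3-(triethylsilyloxy)heptanal, via ozonide 3 (not isolated)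
Conditions: O3, CH2Cl2, −78 °C; then Me2S, −78 °C to rt
Reagents that add atoms: ozone, [O-][O+]=O
Why: Ozonolysis with reductive work-up cleaves the only alkene to the methyl ketone (future C1) and the aldehyde (future C6) without touching the silyl ether or the C4 stereocentre.

Step 3
Reactants: 4 (3S)-6-oxo-3-isopropyl-3-(triethylsilyloxy)heptanal
Product: 5 (5R)-2-methyl-5-isopropyl-5-(triethylsilyloxy)cyclopent-1-ene-1-carbaldehyde
Conditions: piperidine (0.2 equiv), AcOH (0.2 equiv), benzene, reflux (Dean–Stark)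
Reagents that add atoms: none
Why: Amine/acid-catalysed intramolecular aldol condensation (aldehyde enamine onto the methyl ketone, then dehydration) is the classical ring contraction of 6-oxoheptanals to 2-methylcyclopent-1-ene-1-carbaldehydes and builds ring A with the C1 methyl and the C4 carbinol in place.

Step 4
Reactants: 5 (5R)-2-methyl-5-isopropyl-5-(triethylsilyloxy)cyclopent-1-ene-1-carbaldehyde
Product: 6 (R)-2-ethenyl-3-methyl-1-isopropylcyclopent-2-en-1-yl triethylsilyl ether
Conditions: Ph3PCH3Br, KN(SiMe3)2, THF, 0 °C to rt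
Reagents that add atoms: methyltriphenylphosphonium bromide, C[P+](c1ccccc1)(c1ccccc1)c1ccccc1.[Br-]
Why: Wittig methylenation of the hindered enal adds C7 and completes the 1-vinylcyclopentene diene C7=C6–C5=C1.

Step 5
Reactants: 7 ethyl diazoacetate; 8 (tert-butyldimethylsilyloxy)acetaldehyde
Product: 9 ethyl 4-(tert-butyldimethylsilyloxy)-2-diazo-3-hydroxybutanoate
Conditions: DBU (10 mol %), MeCN, rt
Reagents that add atoms: none
Why: Base-catalysed aldol-type addition of the acidic diazoacetate C–H to an aldehyde is a standard route to β-hydroxy-α-diazo esters.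

Step 6
Reactants: 9 ethyl 4-(tert-butyldimethylsilyloxy)-2-diazo-3-hydroxybutanoate
Product: 11 ethyl (E)-4-(tert-butyldimethylsilyloxy)-2-diazobut-3-enoate, via dichlorophosphate 10 (not isolated)
Conditions: POCl3, Et3N, CH2Cl2, 0 °C; used at once
Reagents that add atoms: none
Why: POCl3/Et3N dehydration of β-hydroxy-α-diazo esters is the established entry to vinyldiazoacetates, and elimination can only run towards the silyloxy-bearing carbon to give the E enol ether.

Step 7
Reactants: 6 (R)-2-ethenyl-3-methyl-1-isopropylcyclopent-2-en-1-yl triethylsilyl ether; 11 ethyl (E)-4-(tert-butyldimethylsilyloxy)-2-diazobut-3-enoate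
Product: 13 ethyl 10α-(tert-butyldimethylsilyloxy)-1β-methyl-4α-isopropyl-4β-(triethylsilyloxy)bicyclo[5.3.0]deca-5,8-diene-8-carboxylate, via cis-divinylcyclopropane 12 (not isolated)
Conditions: Rh2(S-DOSP)4 (2 mol %), hexanes, −78 °C to rt, slow addition of 11; then toluene, 80 °C
Reagents that add atoms: none
Why: Rh2(S-DOSP)4 converts 11 into a donor/acceptor rhodium vinylcarbenoid that cyclopropanates the unhindered terminal vinyl group of 6 (C7–C8 and C6–C8 formed) to give cis-divinylcyclopropane 12, which undergoes a [3,3]-sigmatropic (Cope) rearrangement through a boat transition state that forms C10–C1 and cleaves C6–C8. The closest known reaction type is the tandem cyclopropanation/Cope formal (4+3) cycloaddition of vinyldiazoacetates with dienes, including 2-methyl-1-vinylcycloalkenes that give angular-methyl quaternary centres. Ring B (seven-membered) is closed by this (4+3) annulation, that is, intermolecular cyclopropanation followed by ring expansion of the three-membered ring in a six-membered boat array. C1 is set by chirality transfer from the catalyst-controlled cyclopropane carbon C6, because the geometry of the ring alkene is fixed, and C10 (OTBS trans to the C1 methyl, from the E enol ether) is erased later. The step needs site selectivity for the terminal vinyl group over the tetrasubstituted ring alkene (secured by sterics), the cis-divinyl arrangement (inherent to donor/acceptor carbenoids) and catalyst control over the existing C4 stereocentre, which is remote from the cyclopropanation site. Warming is planned because the Cope step must build a quaternary centre on the face of the C4 isopropyl group.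

Step 8
Reactants: 13 ethyl 10α-(tert-butyldimethylsilyloxy)-1β-methyl-4α-isopropyl-4β-(triethylsilyloxy)bicyclo[5.3.0]deca-5,8-diene-8-carboxylate
Product: 15 C6 alcohol (6β-OH and 5β-H expected), via alkylborane 14 (not isolated)
Conditions: BH3·THF, THF, 0 °C to rt; then NaBO3·4H2O, THF/H2O, rt
Reagents that add atoms: sodium perborate, O[B-]1(O)OO[B-](O)(O)OO1.[Na+].[Na+]
Why: Hydroboration–oxidation is selective for the electron-rich trisubstituted C5=C6 over the conjugated enoate and puts boron on the less substituted C6; syn addition from the convex β face is expected, but C6 is re-oxidised and C5 equilibrated in step 13.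

Step 9
Reactants: 15 C6 alcohol
Product: 16 allylic diol (8-hydroxymethyl)
Conditions: iBu2AlH, CH2Cl2, −78 to −20 °C
Reagents that add atoms: none
Why: iBu2AlH reduces the α,β-unsaturated ester by 1,2-addition to the primary allylic alcohol while the silyl ethers survive.

Step 10
Reactants: 16 allylic diol
Product: 18 C8-methyl alkene, via allylic mesylate 17 (not isolated)
Conditions: MsCl (1.1 equiv), Et3N, CH2Cl2, −40 °C; then LiEt3BH, THF, −40 to 0 °C
Reagents that add atoms: none
Why: The primary allylic hydroxyl is mesylated much faster than the hindered secondary C6–OH, and SN2 hydride displacement of the primary mesylate gives the C8 methyl group without allylic transposition.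

Step 11
Reactants: 18 C8-methyl alkene
Product: 19 saturated alcohol (C8 epimer mixture)
Conditions: H2 (1 atm), [Ir(cod)(PCy3)(py)]PF6 (5 mol %), CH2Cl2, rt
Reagents that add atoms: none
Why: Hydroxyl-directed homogeneous hydrogenation saturates the trisubstituted C8=C9 without allylic C–O hydrogenolysis, so that the base equilibration in step 13 cannot draw a β,γ-alkene into conjugation with the C6 ketone.

Step 12
Reactants: 19 saturated alcohol
Product: 20 4β,6,10α-triol
Conditions: HF·pyridine, THF, 0 °C to rt
Reagents that add atoms: none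
Why: Fluoride under non-basic conditions removes both the tertiary triethylsilyl and the secondary tert-butyldimethylsilyl ether in one operation.

Step 13
Reactants: 20 4β,6,10α-triol
Product: 22 trans-fused 4β-hydroxy-6,10-dione (5α-H), via cis-fused dione 21 (not isolated)
Conditions: Dess–Martin periodinane, CH2Cl2, rt; aq. NaHCO3 wash; then DBU (0.3 equiv), CH2Cl2, rt
Reagents that add atoms: none
Why: The periodinane oxidises both secondary alcohols and leaves the tertiary one, and reversible enolisation at C5 should give the thermodynamically preferred trans-fused β-hydroxy ketone, in which C6 is trans to the C4 isopropyl group and hydrogen-bonded to the cis C4–OH.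

Step 14
Reactants: 22 trans-fused 4β-hydroxy-6,10-dione
Product: 23 4β,6α-dihydroxy-10-ketone
Conditions: Me4NBH(OAc)3, AcOH/MeCN (1:1), −30 °C
Reagents that add atoms: none
Why: In this Evans–Saksena reduction the acetoxyborohydride bound to the C4 oxygen delivers hydride intramolecularly to the β face of the C6 ketone, giving the 1,3-anti diol (6α-OH) while the undirected, hindered C10 ketone is not reduced.

Step 15
Reactants: 23 4β,6α-dihydroxy-10-ketone; 24 4-acetoxy-3-methoxybenzoic acid
Product: 25 C6 4-acetoxy-3-methoxybenzoate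
Conditions: DCC, DMAP (cat.), CH2Cl2, 0 °C to rt
Reagents that add atoms: none
Why: Steglich esterification acylates the secondary C6 hydroxyl selectively over the hindered tertiary C4 hydroxyl.

Step 16
Reactants: 25 C6 4-acetoxy-3-methoxybenzoate
Product: 26 C8=C9 enone (phenol still acetylated)
Conditions: IBX (1.5 equiv), DMSO, 65 °C
Reagents that add atoms: none
Why: IBX dehydrogenation of the C10 ketone can only run towards C9 because C1 is quaternary, so both C8 epimers converge on the β-methyl enone; limiting the oxidant should prevent further dehydrogenation.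

Step 17
Reactants: 26 C8=C9 enone
Product: 27 target
Conditions: pyrrolidine (1.5 equiv), CH2Cl2, 0 °C
Reagents that add atoms: none
Why: Aminolysis of the aryl acetate is far faster than attack on the hindered alkyl aroyl ester, and the mild conditions avoid vinylogous β-elimination of the C6 ester.

**Compound list**

1 | (S)-terpinen-4-ol, (1S)-4-methyl-1-(propan-2-yl)cyclohex-3-en-1-ol | CC1=CC[C@](O)(C(C)C)CC1 | starting material
2 | triethyl{[(1S)-4-methyl-1-(propan-2-yl)cyclohex-3-en-1-yl]oxy}silane | CC1=CC[C@](O[Si](CC)(CC)CC)(C(C)C)CC1 | intermediate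
3 | ozonide (1,2,4-trioxolane) of 2 | CC12OC(C[C@](O[Si](CC)(CC)CC)(C(C)C)CC1)OO2 | intermediate
4 | (3S)-6-oxo-3-(propan-2-yl)-3-[(triethylsilyl)oxy]heptanal | CC(=O)CC[C@@](O[Si](CC)(CC)CC)(C(C)C)CC=O | intermediate
5 | (5R)-2-methyl-5-(propan-2-yl)-5-[(triethylsilyl)oxy]cyclopent-1-ene-1-carbaldehyde | O=CC1=C(C)CC[C@@]1(O[Si](CC)(CC)CC)C(C)C | intermediate
6 | triethyl{[(1R)-2-ethenyl-3-methyl-1-(propan-2-yl)cyclopent-2-en-1-yl]oxy}silane | C=CC1=C(C)CC[C@@]1(O[Si](CC)(CC)CC)C(C)C | intermediate
7 | ethyl diazoacetate | CCOC(=O)C=[N+]=[N-] | starting material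
8 | 2-[(tert-butyldimethylsilyl)oxy]acetaldehyde | CC(C)(C)[Si](C)(C)OCC=O | starting material
9 | ethyl 4-[(tert-butyldimethylsilyl)oxy]-2-diazo-3-hydroxybutanoate (racemic) | CCOC(=O)C(=[N+]=[N-])C(O)CO[Si](C)(C)C(C)(C)C | intermediate
10 | dichlorophosphate ester of 9 | CCOC(=O)C(=[N+]=[N-])C(OP(=O)(Cl)Cl)CO[Si](C)(C)C(C)(C)C | intermediate
11 | ethyl (3E)-4-[(tert-butyldimethylsilyl)oxy]-2-diazobut-3-enoate | CCOC(=O)C(=[N+]=[N-])/C=C/O[Si](C)(C)C(C)(C)C | intermediate
12 | ethyl 1-[(E)-2-(tert-butyldimethylsilyloxy)ethenyl]-2-[(5R)-2-methyl-5-isopropyl-5-(triethylsilyloxy)cyclopent-1-en-1-yl]cyclopropane-1-carboxylate, vinyl and cyclopentenyl cis | CCOC(=O)[C@]1(/C=C/O[Si](C)(C)C(C)(C)C)C[C@H]1C1=C(C)CC[C@@]1(O[Si](CC)(CC)CC)C(C)C | intermediate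
13 | ethyl 10α-(tert-butyldimethylsilyloxy)-1β-methyl-4α-isopropyl-4β-(triethylsilyloxy)bicyclo[5.3.0]deca-5,8-diene-8-carboxylate (daucane numbering) | C1C(C(=O)OCC)=C[C@@H](O[Si](C)(C)C(C)(C)C)[C@@]2(C)CC[C@@](O[Si](CC)(CC)CC)(C(C)C)C2=C1 | intermediate
14 | C6 alkylborane from 13 (6β-BH2, 5β-H) | [BH2][C@@H]1CC(C(=O)OCC)=C[C@@H](O[Si](C)(C)C(C)(C)C)[C@@]2(C)CC[C@@](O[Si](CC)(CC)CC)(C(C)C)[C@@H]12 | intermediate
15 | ethyl 6β-hydroxy-5βH-10α-(tert-butyldimethylsilyloxy)-1β-methyl-4α-isopropyl-4β-(triethylsilyloxy)bicyclo[5.3.0]dec-8-ene-8-carboxylate | O[C@@H]1CC(C(=O)OCC)=C[C@@H](O[Si](C)(C)C(C)(C)C)[C@@]2(C)CC[C@@](O[Si](CC)(CC)CC)(C(C)C)[C@@H]12 | intermediate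
16 | 8-(hydroxymethyl) analogue of 15 (allylic diol) | O[C@@H]1CC(CO)=C[C@@H](O[Si](C)(C)C(C)(C)C)[C@@]2(C)CC[C@@](O[Si](CC)(CC)CC)(C(C)C)[C@@H]12 | intermediate
17 | primary allylic methanesulfonate of 16 | O[C@@H]1CC(COS(C)(=O)=O)=C[C@@H](O[Si](C)(C)C(C)(C)C)[C@@]2(C)CC[C@@](O[Si](CC)(CC)CC)(C(C)C)[C@@H]12 | intermediate
18 | 6β-hydroxy-1β,8-dimethyl-4α-isopropyl-10α-(tert-butyldimethylsilyloxy)-4β-(triethylsilyloxy)bicyclo[5.3.0]dec-8-ene | O[C@@H]1CC(C)=C[C@@H](O[Si](C)(C)C(C)(C)C)[C@@]2(C)CC[C@@](O[Si](CC)(CC)CC)(C(C)C)[C@@H]12 | intermediate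
19 | 8,9-dihydro derivative of 18 (C8 epimers) | O[C@@H]1CC(C)C[C@@H](O[Si](C)(C)C(C)(C)C)[C@@]2(C)CC[C@@](O[Si](CC)(CC)CC)(C(C)C)[C@@H]12 | intermediate
20 | 1β,8-dimethyl-4α-isopropylbicyclo[5.3.0]decane-4β,6β,10α-triol (5βH) | O[C@@H]1CC(C)C[C@@H](O)[C@@]2(C)CC[C@@](O)(C(C)C)[C@@H]12 | intermediate
21 | cis-fused 4β-hydroxy-1β,8-dimethyl-4α-isopropylbicyclo[5.3.0]decane-6,10-dione (5βH) | O=C1CC(C)CC(=O)[C@@]2(C)CC[C@@](O)(C(C)C)[C@@H]12 | intermediate
22 | trans-fused 4β-hydroxy-1β,8-dimethyl-4α-isopropylbicyclo[5.3.0]decane-6,10-dione (5αH) | O=C1CC(C)CC(=O)[C@@]2(C)CC[C@@](O)(C(C)C)[C@H]12 | intermediate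
23 | trans-fused 4β,6α-dihydroxy-1β,8-dimethyl-4α-isopropylbicyclo[5.3.0]decan-10-one | O[C@H]1CC(C)CC(=O)[C@@]2(C)CC[C@@](O)(C(C)C)[C@H]12 | intermediate
24 | 4-acetoxy-3-methoxybenzoic acid | COc1cc(C(=O)O)ccc1OC(C)=O | starting material
25 | 6α-(4-acetoxy-3-methoxybenzoate) of 23 | COc1cc(C(=O)O[C@H]2CC(C)CC(=O)[C@@]3(C)CC[C@@](O)(C(C)C)[C@H]23)ccc1OC(C)=O | intermediate
26 | 8,9-didehydro derivative of 25 (β-methyl enone) | COc1cc(C(=O)O[C@H]2CC(C)=CC(=O)[C@@]3(C)CC[C@@](O)(C(C)C)[C@H]23)ccc1OC(C)=O | intermediate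
27 | CNP0136950.2 | COc1cc(C(=O)O[C@H]2CC(C)=CC(=O)[C@@]3(C)CC[C@@](O)(C(C)C)[C@H]23)ccc1O | target

**Step count and risks**

Total step count: 17. Longest linear sequence: 15 (steps 1–4 and 7–17).

Steps most likely to fail:

Step 7. The risk is loss of facial control in the cyclopropanation (the catalyst is overridden by the neighbouring C4 stereocentre), which would pass the wrong configuration on to C1. The fallback replaces catalyst control by auxiliary control; it sets out from diene 6 and aldehyde 8 and returns at diol 16. (S)-Pantolactone is acylated with succinimidyl diazoacetate (Et3N, DMAP) to give (S)-pantolactonyl diazoacetate F1. DBU-catalysed addition of F1 to 8 gives the β-hydroxy diazo ester F2, and POCl3/Et3N gives the pantolactonyl vinyldiazoacetate F3. With the achiral catalyst Rh2(O2CC7H15)4 and diene 6, the same cyclopropanation/Cope sequence gives the pantolactonyl ester analogue of 13, cycloheptadiene F4. Hydroboration/oxidation as in step 8 gives alcohol F5, and iBu2AlH reduction, which also removes the auxiliary, gives 16. The pantolactone enantiomer would be chosen for the required facial sense; (S) is drawn.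

Step 13. The risk is retro-aldol cleavage (or dehydration) of the free β-hydroxy ketone during base equilibration, or incomplete epimerisation at C5. The fallback equilibrates before the tertiary alcohol is unmasked; it sets out from 19 and returns at 22. Dess–Martin oxidation of 19 gives the cis-fused C6 ketone F6 with both silyl ethers in place. DBU then equilibrates C5 to the trans-fused ketone F7, where retro-aldol is impossible. HF·pyridine gives the trans-fused keto diol F8, and a second Dess–Martin oxidation gives 22.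

Step 14. The risk is slow exchange of the hindered tertiary hydroxyl onto boron, so that hydride delivery is undirected and facial selectivity at C6 is poor. The fallback uses undirected reduction followed by inversion; it sets out from 22 and returns at 25. LiBH(sBu)3 at −78 °C reduces the less hindered C6 ketone from the open α face to the 6β-alcohol F9. Mitsunobu esterification of F9 with acid 24 (PPh3, DIAD) inverts C6 and gives ester 25 directly.

Further compounds
F1 | step 7 | (S)-pantolactonyl diazoacetate | CC1(C)COC(=O)[C@H]1OC(=O)C=[N+]=[N-]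
F2 | step 7 | (S)-pantolactonyl 4-(tert-butyldimethylsilyloxy)-2-diazo-3-hydroxybutanoate | CC1(C)COC(=O)[C@H]1OC(=O)C(=[N+]=[N-])C(O)CO[Si](C)(C)C(C)(C)C
F3 | step 7 | (S)-pantolactonyl (E)-4-(tert-butyldimethylsilyloxy)-2-diazobut-3-enoate | CC1(C)COC(=O)[C@H]1OC(=O)C(=[N+]=[N-])/C=C/O[Si](C)(C)C(C)(C)C
F4 | step 7 | (S)-pantolactonyl ester analogue of 13 | C1C(C(=O)O[C@@H]3C(=O)OCC3(C)C)=C[C@@H](O[Si](C)(C)C(C)(C)C)[C@@]2(C)CC[C@@](O[Si](CC)(CC)CC)(C(C)C)C2=C1
F5 | step 7 | (S)-pantolactonyl ester analogue of 15 | O[C@@H]1CC(C(=O)O[C@@H]3C(=O)OCC3(C)C)=C[C@@H](O[Si](C)(C)C(C)(C)C)[C@@]2(C)CC[C@@](O[Si](CC)(CC)CC)(C(C)C)[C@@H]12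
F6 | step 13 | cis-fused C6 ketone of 19 (silyl ethers intact) | O=C1CC(C)C[C@@H](O[Si](C)(C)C(C)(C)C)[C@@]2(C)CC[C@@](O[Si](CC)(CC)CC)(C(C)C)[C@@H]12
F7 | step 13 | trans-fused C6 ketone (silyl ethers intact) | O=C1CC(C)C[C@@H](O[Si](C)(C)C(C)(C)C)[C@@]2(C)CC[C@@](O[Si](CC)(CC)CC)(C(C)C)[C@H]12
F8 | step 13 | trans-fused 4β,10α-dihydroxy-6-ketone | O=C1CC(C)C[C@@H](O)[C@@]2(C)CC[C@@](O)(C(C)C)[C@H]12
F9 | step 14 | trans-fused 4β,6β-dihydroxy-10-ketone (6-epimer of 23) | O[C@@H]1CC(C)CC(=O)[C@@]2(C)CC[C@@](O)(C(C)C)[C@H]12
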